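**Retrosynthetic overview**
- Target ⇐ hydroazulene-3,4,8-triol by two site-selective acylations: tiglate at the allylic hydroxyl while the 1,3-diol is masked as a boronate, then the 4-hydroxybenzoate.
- Triol ⇐ bicyclic β-hydroxy ketone (chelation-controlled reduction, carbamate cleavage) ⇐ ring-closing metathesis that forms the C8=C9 alkene; the seven-membered ring is formed second.
- Metathesis diene ⇐ aldehyde plus a methallyl nucleophile; aldehyde ⇐ key C1–C10 bond (quaternary carbon and O-bearing C10 together) by an anionic oxy-Cope [3,3] rearrangement of a 1,5-dien-3-ol carrying a (Z)-enol carbamate.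
- 1,5-Dien-3-ol ⇐ Hoppe homoaldol addition of a titanated allyl carbamate to a cyclopentene carbaldehyde.
- Cyclopentene carbaldehyde (five-membered ring, formed first) ⇐ (S)-terpinen-4-ol by ozonolysis and intramolecular aldol ring contraction; its carbinol carbon is the only purchased stereocentre and controls all the others.

Assumption: (S)-(+)-terpinen-4-ol is bought in high enantiomeric purity; the ee of that lot sets the ee of the target.

Atom labels C1–C10 below follow daucane numbering: C1 = methyl-bearing ring-fusion carbon, C4 = C(OH)(iPr), C5 = ring-fusion CH, C6 = CH–O(aroyl), C8 = methyl-bearing alkene carbon, C10 = CH–O(tigloyl). The target has α = 4-OH, 6-O, 10-O and β = 1-Me, 5-H, 4-iPr. The route is a design; it has not been run.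

**Step 1**
Reactants: 1 (S)-(+)-terpinen-4-ol
Product: 3 (5R)-5-hydroxy-2-methyl-5-(propan-2-yl)cyclopent-1-ene-1-carbaldehyde, via keto aldehyde 2 (not isolated)
Conditions: O3, CH2Cl2, −78 °C; PPh3, −78 °C → rt; then piperidine (0.2 equiv), AcOH (0.2 equiv), 40 °C
Reagents that add atoms: ozone, [O-][O+]=O
Why: Ozonolysis cleaves the ring alkene and the aldehyde-derived enamine then closes the five-membered ring by a 5-exo intramolecular aldol (Mannich-type) condensation onto the methyl ketone, losing the newly formed β-leaving group and not the hindered isopropyl carbinol, so the purchased stereocentre (C4) is carried over untouched.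

**Step 2**
Reactants: 4 prop-2-en-1-ol (allyl alcohol)
Product: 5 prop-2-en-1-yl N,N-di(propan-2-yl)carbamate
Conditions: NaH, THF, 0 °C; iPr2NCOCl, reflux
Reagents that add atoms: N,N-diisopropylcarbamoyl chloride, CC(C)N(C(C)C)C(Cl)=O
Why: Simple O-carbamoylation gives the Hoppe-type allyl carbamate; no stereocentre is involved.

**Step 3**
Reactants: 3 (5R)-5-hydroxy-2-methyl-5-(propan-2-yl)cyclopent-1-ene-1-carbaldehyde; 5 prop-2-en-1-yl N,N-di(propan-2-yl)carbamate
Product: 8 (1Z,4R)-4-hydroxy-4-[(5R)-5-hydroxy-2-methyl-5-(propan-2-yl)cyclopent-1-en-1-yl]but-1-en-1-yl N,N-di(propan-2-yl)carbamate, via lithiated carbamate 6 (not isolated), via titanium reagent 7 (not isolated)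
Conditions: 5 (2.5 equiv), sBuLi, TMEDA, Et2O, −78 °C; ClTi(OiPr)3, −78 °C; then 3, −78 → −40 °C; 2 M HCl
Reagents that add atoms: none
Why: Hoppe homoaldol reaction, in which the titanated allyl carbamate adds 1,2 through its γ-carbon in a closed six-membered transition state to give the (Z)-enol carbamate, and exchange of the free tertiary hydroxyl onto titanium chelates the s-trans aldehyde and delivers the reagent to the face syn to that hydroxyl, setting the (R)-carbinol.

**Step 4**
Reactants: 8 (1Z,4R)-4-hydroxy-4-[(5R)-5-hydroxy-2-methyl-5-(propan-2-yl)cyclopent-1-en-1-yl]but-1-en-1-yl N,N-di(propan-2-yl)carbamate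
Product: 11 (1S)-1-[(1R,2R,3R)-2-formyl-3-hydroxy-1-methyl-3-(propan-2-yl)cyclopentyl]prop-2-en-1-yl N,N-di(propan-2-yl)carbamate, via dipotassium dialkoxide 9 (not isolated), via dipotassium enolate 10 (not isolated)
Conditions: KH (3 equiv), 18-crown-6 (3 equiv), THF, 0 → 40 °C; AcOH, −78 °C; then Et3N (0.2 equiv), CH2Cl2, rt
Reagents that add atoms: none
Why: Anionic oxy-Cope [3,3]-sigmatropic rearrangement through a chair transition state in which the carbinol hydrogen eclipses the ring methyl (A1,3 strain), so the allyl unit migrates suprafacially on the hydroxyl-bearing face with the (Z)-carbamoyloxy group axial, creating quaternary C1 (R) and C10 (S) in one event, while C5 is set on equilibration with the formyl group trans to isopropyl and hydrogen-bonded to the cis hydroxyl.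

**Step 5**
Reactants: 11 (1S)-1-[(1R,2R,3R)-2-formyl-3-hydroxy-1-methyl-3-(propan-2-yl)cyclopentyl]prop-2-en-1-yl N,N-di(propan-2-yl)carbamate
Product: 12 (1S)-1-[(1R,2S,3R)-3-hydroxy-2-[(1S)-1-hydroxy-3-methylbut-3-en-1-yl]-1-methyl-3-(propan-2-yl)cyclopentyl]prop-2-en-1-yl N,N-di(propan-2-yl)carbamate (major carbinol epimer; the minor one is carried along)
Conditions: 2-methylallylmagnesium chloride CH2=C(CH3)CH2MgCl (3 equiv), THF, −78 °C; aq. NH4Cl
Reagents that add atoms: 2-methylallylmagnesium chloride, CC(=C)C[Mg]Cl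
Why: Grignard 1,2-addition to the aldehyde brings in C7 and C8; the β-alkoxide chelate model predicts the 6-epi carbinol, but this centre need not be controlled because it is oxidised in step 7 and reset in step 8.

**Step 6**
Reactants: 12 (the diene from step 5)
Product: 13 (3R,3aS,4S,8S,8aR)-3,4-dihydroxy-6,8a-dimethyl-3-(propan-2-yl)-1,2,3,3a,4,5,8,8a-octahydroazulen-8-yl N,N-di(propan-2-yl)carbamate (major C4 epimer)
Conditions: second-generation Grubbs catalyst RuCl2(=CHPh)(H2IMes)(PCy3) (10 mol %), toluene (5 mM), 80 °C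
Reagents that add atoms: none
Why: Ring-closing metathesis between the vinyl group and the 1,1-disubstituted alkene, held cis on the cyclopentane, closes the seven-membered ring as the trisubstituted C8=C9 alkene with loss of ethene and touches no stereocentre.

**Step 7**
Reactants: 13 (the bicyclic diol carbamate from step 6)
Product: 14 (3R,3aR,8S,8aR)-3-hydroxy-6,8a-dimethyl-4-oxo-3-(propan-2-yl)-1,2,3,3a,4,5,8,8a-octahydroazulen-8-yl N,N-di(propan-2-yl)carbamate
Conditions: Dess–Martin periodinane, pyridine, CH2Cl2, 0 °C → rt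
Reagents that add atoms: none
Why: Dess–Martin oxidation of the only oxidisable alcohol (the tertiary hydroxyl is inert and the C10 oxygen is masked as the carbamate) converges both C6 epimers on one β-hydroxy ketone under buffered conditions that neither epimerise C5 nor move the β,γ-alkene.

**Step 8**
Reactants: 14 (the β-hydroxy ketone from step 7)
Product: 16 (3R,3aS,4R,8S,8aR)-6,8a-dimethyl-3-(propan-2-yl)-1,2,3,3a,4,5,8,8a-octahydroazulene-3,4,8-triol, via hydroxy carbamate 15 (not isolated)
Conditions: LiAlH4 (5 equiv), LiI, Et2O–THF, −78 °C; then 45 °C; H2O, 15% NaOH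
Reagents that add atoms: none
Why: Chelation-controlled hydride reduction (lithium bridging the C4 alkoxide and the ketone) attacks from the convex face past H5 to give the 6α alcohol, and on warming LiAlH4 reductively cleaves the N,N-diisopropylcarbamate to free the C10 hydroxyl.

**Step 9**
Reactants: 16 (the triol from step 8)
Product: 19 (3R,3aS,4R,8S,8aR)-3,4-dihydroxy-6,8a-dimethyl-3-(propan-2-yl)-1,2,3,3a,4,5,8,8a-octahydroazulen-8-yl (2E)-2-methylbut-2-enoate, via phenylboronate 17 (not isolated), via tigloylated boronate 18 (not isolated)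
Conditions: PhB(OH)2 (1.05 equiv), 4 Å MS, CH2Cl2, rt; then (E)-2-methylbut-2-enoyl chloride (3 equiv), pyridine, DMAP (0.2 equiv), 0 °C → rt; then pinacol (3 equiv), rt
Reagents that add atoms: tigloyl chloride, C/C=C(\C)C(Cl)=O
Why: The cis 1,3-diol (tertiary C4–OH and secondary C6–OH) is masked in the flask as a six-membered phenylboronate, so DMAP-catalysed acylation can only occur at the allylic C10 hydroxyl, and pinacol transesterification then releases the diol.

**Step 10**
Reactants: 19 (the tiglate diol from step 9)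
Product: 21 (3R,3aS,4R,8S,8aR)-3-hydroxy-6,8a-dimethyl-8-{[(2E)-2-methylbut-2-enoyl]oxy}-3-(propan-2-yl)-1,2,3,3a,4,5,8,8a-octahydroazulen-4-yl 4-hydroxybenzoate (CNP0273650.13), via aryl acetate 20 (not isolated)
Conditions: 4-acetoxybenzoyl chloride (1.5 equiv), DMAP (0.3 equiv), pyridine, CH2Cl2, 0 °C → rt; then NH3 (7 M in MeOH), 0 °C
Reagents that add atoms: 4-acetoxybenzoyl chloride, CC(=O)Oc1ccc(cc1)C(Cl)=O
Why: DMAP-catalysed acyl transfer esterifies the secondary C6 hydroxyl and not the hindered tertiary one, and ammonolysis then cleaves the far more labile aryl acetate selectively to unmask the phenol.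

**Compound list**
1 | (S)-(+)-terpinen-4-ol, (1S)-4-methyl-1-(propan-2-yl)cyclohex-3-en-1-ol | CC1=CC[C@](O)(C(C)C)CC1 | starting material
2 | (3S)-3-hydroxy-6-oxo-3-(propan-2-yl)heptanal | O=CC[C@](O)(C(C)C)CCC(C)=O | intermediate (not isolated)
3 | (5R)-5-hydroxy-2-methyl-5-(propan-2-yl)cyclopent-1-ene-1-carbaldehyde | CC1=C(C=O)[C@](O)(C(C)C)CC1 | intermediate
4 | prop-2-en-1-ol | C=CCO | starting material
5 | prop-2-en-1-yl N,N-di(propan-2-yl)carbamate | C=CCOC(=O)N(C(C)C)C(C)C | intermediate
6 | 1-lithioprop-2-en-1-yl N,N-di(propan-2-yl)carbamate (TMEDA complex, configurationally labile) | [Li]C(C=C)OC(=O)N(C(C)C)C(C)C | intermediate (not isolated)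
7 | 1-[tri(propan-2-yloxy)titanio]prop-2-en-1-yl N,N-di(propan-2-yl)carbamate | C=CC(OC(=O)N(C(C)C)C(C)C)[Ti](OC(C)C)(OC(C)C)OC(C)C | intermediate (not isolated)
8 | (1Z,4R)-4-hydroxy-4-[(5R)-5-hydroxy-2-methyl-5-(propan-2-yl)cyclopent-1-en-1-yl]but-1-en-1-yl N,N-di(propan-2-yl)carbamate | CC1=C([C@H](O)C/C=C\OC(=O)N(C(C)C)C(C)C)[C@](O)(C(C)C)CC1 | intermediate
9 | dipotassium dialkoxide of 8 | CC1=C([C@H]([O-])C/C=C\OC(=O)N(C(C)C)C(C)C)[C@]([O-])(C(C)C)CC1.[K+].[K+] | intermediate (not isolated)
10 | dipotassium enolate/alkoxide of 11 (enolate at the exocyclic C5=C6 bond, alkoxide at C4) | [O-]C=C1[C@](C)([C@@H](OC(=O)N(C(C)C)C(C)C)C=C)CC[C@@]1([O-])C(C)C.[K+].[K+] | intermediate (not isolated)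
11 | (1S)-1-[(1R,2R,3R)-2-formyl-3-hydroxy-1-methyl-3-(propan-2-yl)cyclopentyl]prop-2-en-1-yl N,N-di(propan-2-yl)carbamate | O=C[C@@H]1[C@](C)([C@@H](OC(=O)N(C(C)C)C(C)C)C=C)CC[C@@]1(O)C(C)C | intermediate
12 | (1S)-1-[(1R,2S,3R)-3-hydroxy-2-[(1S)-1-hydroxy-3-methylbut-3-en-1-yl]-1-methyl-3-(propan-2-yl)cyclopentyl]prop-2-en-1-yl N,N-di(propan-2-yl)carbamate (major epimer) | CC(=C)C[C@H](O)[C@@H]1[C@](C)([C@@H](OC(=O)N(C(C)C)C(C)C)C=C)CC[C@@]1(O)C(C)C | intermediate
13 | (3R,3aS,4S,8S,8aR)-3,4-dihydroxy-6,8a-dimethyl-3-(propan-2-yl)-1,2,3,3a,4,5,8,8a-octahydroazulen-8-yl N,N-di(propan-2-yl)carbamate (major epimer) | CC(C)N(C(C)C)C(=O)O[C@H]1C=C(C)C[C@H](O)[C@@H]2[C@@]1(C)CC[C@@]2(O)C(C)C | intermediate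
14 | (3R,3aR,8S,8aR)-3-hydroxy-6,8a-dimethyl-4-oxo-3-(propan-2-yl)-1,2,3,3a,4,5,8,8a-octahydroazulen-8-yl N,N-di(propan-2-yl)carbamate | CC(C)N(C(C)C)C(=O)O[C@H]1C=C(C)CC(=O)[C@@H]2[C@@]1(C)CC[C@@]2(O)C(C)C | intermediate
15 | (3R,3aS,4R,8S,8aR)-3,4-dihydroxy-6,8a-dimethyl-3-(propan-2-yl)-1,2,3,3a,4,5,8,8a-octahydroazulen-8-yl N,N-di(propan-2-yl)carbamate | CC(C)N(C(C)C)C(=O)O[C@H]1C=C(C)C[C@@H](O)[C@@H]2[C@@]1(C)CC[C@@]2(O)C(C)C | intermediate (not isolated)
16 | (3R,3aS,4R,8S,8aR)-6,8a-dimethyl-3-(propan-2-yl)-1,2,3,3a,4,5,8,8a-octahydroazulene-3,4,8-triol | O[C@H]1C=C(C)C[C@@H](O)[C@@H]2[C@@]1(C)CC[C@@]2(O)C(C)C | intermediate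
17 | cyclic phenylboronate of 16 across O3 and O4 (six-membered dioxaborinane; 8-OH free) | O[C@H]1C=C(C)C[C@H]2OB(c3ccccc3)O[C@@]4(C(C)C)CC[C@]1(C)[C@@H]24 | intermediate (not isolated)
18 | 8-O-[(2E)-2-methylbut-2-enoyl] derivative of 17 | C/C=C(\C)C(=O)O[C@H]1C=C(C)C[C@H]2OB(c3ccccc3)O[C@@]4(C(C)C)CC[C@]1(C)[C@@H]24 | intermediate (not isolated)
19 | (3R,3aS,4R,8S,8aR)-3,4-dihydroxy-6,8a-dimethyl-3-(propan-2-yl)-1,2,3,3a,4,5,8,8a-octahydroazulen-8-yl (2E)-2-methylbut-2-enoate | C/C=C(\C)C(=O)O[C@H]1C=C(C)C[C@@H](O)[C@@H]2[C@@]1(C)CC[C@@]2(O)C(C)C | intermediate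
20 | (3R,3aS,4R,8S,8aR)-3-hydroxy-6,8a-dimethyl-8-{[(2E)-2-methylbut-2-enoyl]oxy}-3-(propan-2-yl)-1,2,3,3a,4,5,8,8a-octahydroazulen-4-yl 4-(acetyloxy)benzoate | C/C=C(\C)C(=O)O[C@H]1C=C(C)C[C@@H](OC(=O)c2ccc(OC(C)=O)cc2)[C@@H]2[C@@]1(C)CC[C@@]2(O)C(C)C | intermediate (not isolated)
21 | (3R,3aS,4R,8S,8aR)-3-hydroxy-6,8a-dimethyl-8-{[(2E)-2-methylbut-2-enoyl]oxy}-3-(propan-2-yl)-1,2,3,3a,4,5,8,8a-octahydroazulen-4-yl 4-hydroxybenzoate | C/C=C(\C)C(=O)O[C@H]1C=C(C)C[C@@H](OC(=O)c2ccc(O)cc2)[C@@H]2[C@@]1(C)CC[C@@]2(O)C(C)C | target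

**Step count**
Total: 10 steps. Longest linear sequence: 9 steps (1 → 21 through steps 1 and 3–10); step 2 is the one-step side branch.

**Three steps most likely to fail, each with a fallback**

The homoaldol addition of step 3 carries the most stereochemical weight, because the carbinol configuration it sets decides which face of the cyclopentene receives C10 in step 4. If delivery through the titanium-bound tertiary alkoxide is poor, the fallback sets out from 3 (with 5) and comes back at 8. The addition is run without relying on delivery (6 titanated with Ti(OiPr)4) and the two carbinol epimers are separated on silica. The unwanted (1Z,4S)-epimer of 8 F1 is then inverted by a Mitsunobu reaction (4-nitrobenzoic acid, PPh3, DIAD, THF, 0 °C) to the (R)-configured 4-nitrobenzoate F2. Methanolysis (K2CO3 cat., MeOH) returns 8. Stereocontrol then comes from separation and SN2 inversion instead of from direction by the substrate.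

The anionic oxy-Cope rearrangement of step 4 must form a quaternary carbon next to an enol carbamate terminus, and the potassium alkoxide could instead fragment by retro-homoaldol cleavage back to 3. The fallback sets out from 8 and comes back at 11, and it leaves the charge-accelerated manifold for a neutral one. Both hydroxyls are silylated with N-(trimethylsilyl)imidazole to give the bis(trimethylsilyl) ether F3, which has no alkoxide to fragment. Heating F3 in o-dichlorobenzene at about 210 °C in a sealed, base-washed tube effects the thermal siloxy-Cope [3,3] shift through the same chair to the trimethylsilyl enol ether F4. Citric acid in MeOH then removes both silyl groups and gives 11.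

The one-pot site-selective tigloylation of step 9 depends on clean, complete boronate formation at a hindered tertiary/secondary diol; if the boronate is incomplete or labile under the acylation, C6 and C10 esters will mix. The fallback sets out from 16 and comes back at 19, using an isolated protecting group instead of a transient one. 2,2-Dimethoxypropane with PPTS converts the 1,3-diol into the acetonide F5, which can be purified. Tigloyl chloride, pyridine and DMAP acylate the remaining allylic hydroxyl to the tiglate acetonide F6. Aqueous acetic acid in THF at 40 °C then removes the acetal to give 19.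

**Further compounds**
F1 | step 3 | (1Z,4S)-4-hydroxy-4-[(5R)-5-hydroxy-2-methyl-5-(propan-2-yl)cyclopent-1-en-1-yl]but-1-en-1-yl N,N-di(propan-2-yl)carbamate | CC1=C([C@@H](O)C/C=C\OC(=O)N(C(C)C)C(C)C)[C@](O)(C(C)C)CC1
F2 | step 3 | (1R,3Z)-4-{[di(propan-2-yl)carbamoyl]oxy}-1-[(5R)-5-hydroxy-2-methyl-5-(propan-2-yl)cyclopent-1-en-1-yl]but-3-en-1-yl 4-nitrobenzoate | CC1=C([C@H](OC(=O)c2ccc(cc2)[N+](=O)[O-])C/C=C\OC(=O)N(C(C)C)C(C)C)[C@](O)(C(C)C)CC1
F3 | step 4 | bis(trimethylsilyl) ether of 8 | CC1=C([C@H](O[Si](C)(C)C)C/C=C\OC(=O)N(C(C)C)C(C)C)[C@](O[Si](C)(C)C)(C(C)C)CC1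
F4 | step 4 | trimethylsilyl enol ether of 11, also silylated at the tertiary hydroxyl | C[Si](C)(C)OC=C1[C@](C)([C@@H](OC(=O)N(C(C)C)C(C)C)C=C)CC[C@@]1(O[Si](C)(C)C)C(C)C
F5 | step 9 | 3,4-O-isopropylidene acetal (acetonide) of 16 | O[C@H]1C=C(C)C[C@H]2OC(C)(C)O[C@@]3(C(C)C)CC[C@]1(C)[C@@H]23
F6 | step 9 | 8-O-[(2E)-2-methylbut-2-enoyl] derivative of F5 | C/C=C(\C)C(=O)O[C@H]1C=C(C)C[C@H]2OC(C)(C)O[C@@]3(C(C)C)CC[C@]1(C)[C@@H]23
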